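Remark on the chemistry: the target is achiral; the stereogenic carbons that appear on the way (C6 of 14, the bridgeheads of 17) are racemic and are erased, so no configuration has to be controlled.

## The problem

Compound 21, 2,4-dihydroxy-5-methyl-6-(13-methyltetradecyl)benzoic acid, is a single benzene ring with five substituents and one ring hydrogen. In benzoic acid numbering, used throughout, C1 carries CO2H, C2 and C4 carry OH, C3 is CH, C5 carries CH3 and C6 carries the iso-branched C15 chain. There is no ring fusion and no stereocentre, so the difficulty is regiochemical: three contiguous carbon substituents (C5 methyl, C6 chain, C1 carboxyl) must sit in a fixed order against two meta oxygens, and stepwise substitution of a resorcinol does not deliver this cleanly because C1, C3 and C5 are all activated. The side chain is twelve methylenes ending in an isopropyl group, has no functional handle, and must be built by sp3–sp3 coupling and carried as a spectator. The fragile part is the β-resorcylic acid: the electron-rich ring loses CO2 on heating or in acid, while an ester at C1, flanked by the C2 oxygen and the C6 chain, resists saponification. The acid therefore has to be unveiled last, under neutral conditions at room temperature. A short ring synthesis is possible because C2–C3–C4–C5 is a 1,3-dioxygenated butadiene with the methyl group on its C5 terminus, and C1–C6 is the triple bond of a 2-alkynoate with the chain on the β-carbon. Two bonds (C1–C2 and C5–C6) join these pieces, and a CH2CH2 bridge between C2 and C5 can hold the diene s-cis and then leave as ethene.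

## Retrosynthesis

**21 from 19.** The two O–CH2Ph bonds are cut, leading from acid 21 to phenol 19, with acid 20 as the expected half-way stage. The neighbouring choice, a methyl ether and a methyl ester, would need Lewis-acid demethylation and saponification of a di-ortho-substituted benzoate, under conditions where 21 decarboxylates. Hydrogenolysis breaks bonds remote from the hindered carbonyl. Compound 19 is no simpler in skeleton but is stable and chromatographable. The forward step must remove both benzyl groups in one neutral operation.

**19 from 18.** The O–Si bond at C4 is cut. The silyl group is what remains of the silyl dienol ether used in the ring synthesis. A tert-butyldimethylsilyl group is preferred to a trimethylsilyl group so that diene and arene survive prolonged heating and chromatography. The forward step needs a fluoride source that leaves both benzyl groups alone.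

**18 from 16 and 9.** The ring is opened at C1–C2 and C5–C6, giving diene 16 and ynoate 9; cycloadduct 17 lies between them and loses its two saturated ring carbons as a gaseous two-carbon olefin. This cut is preferred to a C1–C6 aldol closure or a C5–C6/C3–C4 annulation because it is redox-neutral and brings the carboxyl carbon in with the dienophile, so no oxidant and no late C–H functionalisation of the arene is needed. The pentasubstituted arene is reduced to a trisubstituted cyclohexadiene and a linear ester that already holds the whole chain. The forward reaction must be regioselective and must outpace thermal decay of the diene.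

**16 from 14.** The enol O–Si bond is cut, giving enone 14 by way of its kinetic enolate 15. Double silylation of a 4-methylcyclohexane-1,3-dione would be shorter in principle but cannot tell the two carbonyl groups apart. In 14 the enol ether already fixes which oxygen is which. The forward step needs deprotonation at the C6 methine and O-silylation of a tetrasubstituted enolate.

**14 from 12.** The C6–CH3 bond is cut. Kinetic deprotonation of vinylogous ester 12 occurs only at the α′ carbon (enolate 13), so the methyl position is unambiguous. Putting the methyl group on the finished arene instead would depend on a selective substitution between C3 and C5. The forward step is a single C-methylation that must stop at mono-alkylation.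

**12 from 10 and 11.** The enol ether C–O bond is cut, giving cyclohexane-1,3-dione 10 and benzyl alcohol 11. The dione is symmetrical, so there is no regiochemical question. Choosing the benzyl enol ether here is what allows the hydrogenolytic endgame.

**9 from 6 and 7.** The bond between the carboxyl carbon and the alkyne is cut, giving terminal alkyne 6 and benzyl chloroformate 7, joined through lithium alkynide 8. This puts the ester group of choice on the dienophile in one step. The forward step must avoid double addition to the chloroformate.

**6 from 5, and 5 from 4.** The C(sp)–C(sp3) bond is cut, leaving primary bromide 5 for displacement by a two-carbon acetylide nucleophile. Bromide 5 comes from alcohol 4 by functional-group interchange. Both steps are standard for an unbranched primary centre.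

**4 from 1 and 2.** The sp3–sp3 bond four carbons from the chain end is cut, giving 11-bromoundecan-1-ol 1 and isobutylmagnesium bromide 2. A primary Grignard reagent is preferred to an isopropyl one because primary alkylcopper intermediates are less prone to β-hydride elimination. The hydroxyl is carried as its magnesium alkoxide 3, so no protecting group is needed.

## Roads not taken

**Alternative 1:** The ring is cut at C5–C6 and C3–C4 and built at the cyclohexane-1,3-dione oxidation level. The silyl ketene acetal 1-methoxy-1-(trimethylsilyloxy)prop-1-ene A3 adds in a Lewis-acid-promoted Mukaiyama–Michael reaction to methyl 2-acetyl-16-methylheptadec-2-enoate A2. Alkoxide in the same flask then closes the ring by Dieckmann condensation to methyl 5-methyl-6-(13-methyltetradecyl)-2,4-dioxocyclohexane-1-carboxylate A1.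
- Merits: cheap reagents, low temperatures, regiochemistry fixed by connectivity, and both oxygens free of protecting groups. It is also shorter, about six operations from a chain alcohol against ten here.
- Weak points: A1 is two hydrogens short of aromatic. Halogenation–dehydrohalogenation or quinone dehydrogenation of so electron-rich a resorcylate, with C3–H open, invites ring halogenation or over-oxidation. The chain must be supplied as an aldehyde one carbon longer than alcohol 4. The methyl ester of A1 sits in the same hindered position that makes saponification of such benzoates difficult.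
- Comparison: Alternative 1 is shorter and cooler. The chosen route offsets this with an aromatisation that needs no oxidant (ethene leaves from 17) and an ester in 9 that is cleaved by hydrogenolysis. The benzyl ester idea could be carried over to Alternative 1, but the oxidation step could not be avoided.

**Alternative 2:** The ring is cut at C2–C3, C4–C5 and C1–C2. Heating 2-methyl-3-(13-methyltetradecyl)cyclobut-2-en-1-one A5 with ethoxyethyne A6 starts a Danheiser benzannulation: ring opening to a vinylketene, [2+2] addition, second ring opening and 6π closure. The product is 3-ethoxy-4-methyl-5-(13-methyltetradecyl)phenol A4.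
- Merits: a regiospecific cascade at a lower temperature than the key step here. The methyl/chain adjacency is fixed in A5, and the C2 oxygen arrives free.
- Weak points: A4 has hydrogen at C1, so the carboxyl carbon is still missing. It would have to be introduced by a Kolbe–Schmitt-type carboxylation at the position flanked by OH and the chain, in competition with C3 between the two oxygens, under conditions close to those that decarboxylate the product. The ethyl ether at C4 needs a boron trihalide for cleavage. A5 needs its own regiodefined four-membered-ring synthesis, and A6 is volatile and costly.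
- Comparison: length is similar and the thermal demand is lower, which counts in its favour. The chosen route offsets this by placing the carboxyl in the ring-forming step (9 carries it), so the crowded C1 position is never functionalised on a finished arene.

**Alternative 3:** The ring is cut at C1–C6 of a tetraketide. The diketo-dioxinone 6-(3,17-dimethyl-2,4-dioxooctadecyl)-2,2-dimethyl-4H-1,3-dioxin-4-one A8 is heated with benzyl alcohol 11. Retro-[4+2] fragmentation releases an acylketene, which is trapped as benzyl 6,20-dimethyl-3,5,7-trioxohenicosanoate A9. Mild base then brings about aldol closure and dehydration to benzyl 2,4-dihydroxy-5-methyl-6-(13-methyltetradecyl)benzoate A7. Hydrogenolysis of A7 would give 21.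
- Merits: biomimetic, no phenol protection, mild temperatures, the same neutral final step as here, and probably two or three steps fewer.
- Weak points: A8 must be made by C-acylation of a dioxinone keto-dianion with a long-chain acyl donor at the carbon that carries the methyl group. The resulting 2-methyl-1,3-diketone is prone to O-acylation and retro-Claisen cleavage. The methyl branch hinders the C6 ketone, so pyrone formation or the alternative aldol from the chain-side methylene can compete. The polycarbonyl intermediates are hard to purify.
- Comparison: Alternative 3 is as good or better in step count and mildness. The chosen route offsets this with a concerted ring closure whose regiochemistry does not depend on which of several condensations wins, and with non-enolisable intermediates (9, 16, 18) that can be purified and stored.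

Key step: step 8

## Route

Step 1
Reactants: 1 11-bromoundecan-1-ol; 2 isobutylmagnesium bromide
Product: 4 13-methyltetradecan-1-ol, via bromomagnesium 11-bromoundecan-1-olate 3 (not isolated)
Conditions: 2 (3 equiv), Li2CuCl4 (3 mol %), THF, −78 °C to rt; aq NH4Cl
Reagents that add atoms: none
Why: Copper-catalysed Kochi cross-coupling of a primary alkyl bromide with a primary alkyl Grignard reagent; the first equivalent of 2 turns the hydroxyl into alkoxide 3, which is inert to the organocopper, and a primary alkyl group on copper has little tendency to β-hydride elimination.

Step 2
Reactants: 4 13-methyltetradecan-1-ol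
Product: 5 1-bromo-13-methyltetradecane
Conditions: CBr4, PPh3, CH2Cl2, 0 °C to rt
Reagents that add atoms: carbon tetrabromide, BrC(Br)(Br)Br
Why: Appel reaction: the alkoxyphosphonium ion of the primary alcohol is displaced by bromide in an SN2 step, and the saturated chain offers no path for rearrangement.

Step 3
Reactants: 5 1-bromo-13-methyltetradecane
Product: 6 15-methylhexadec-1-yne
Conditions: LiC≡CH·H2NCH2CH2NH2, DMSO, 15 °C to rt
Reagents that add atoms: lithium acetylide–ethylenediamine complex, [Li]C#C.NCCN
Why: SN2 alkylation of an acetylide by an unhindered primary bromide in a dipolar aprotic solvent; at room temperature the complex should not move the triple bond inward.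

Step 4
Reactants: 6 15-methylhexadec-1-yne; 7 benzyl chloroformate
Product: 9 benzyl 16-methylheptadec-2-ynoate, via (15-methylhexadec-1-yn-1-yl)lithium 8 (not isolated)
Conditions: n-BuLi, THF, −78 °C; then 7 (1.3 equiv), −78 to 0 °C
Reagents that add atoms: none
Why: Alkoxycarbonylation of a lithium alkynide with a chloroformate; a slight excess of 7 at low temperature prevents a second alkynide from adding to the product, and the benzyl ester is chosen so that the acid can later be freed by hydrogenolysis.

Step 5
Reactants: 10 cyclohexane-1,3-dione; 11 benzyl alcohol
Product: 12 3-(benzyloxy)cyclohex-2-en-1-one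
Conditions: TsOH·H2O (cat.), toluene, reflux, Dean–Stark
Reagents that add atoms: none
Why: Acid-catalysed condensation of a cyclic 1,3-dione with an alcohol (vinylogous ester formation), driven by azeotropic removal of water; the dione is symmetrical, so only one enol ether can form.

Step 6
Reactants: 12 3-(benzyloxy)cyclohex-2-en-1-one
Product: 14 3-(benzyloxy)-6-methylcyclohex-2-en-1-one (racemic), via lithium 5-(benzyloxy)cyclohexa-1,5-dien-1-olate 13 (not isolated)
Conditions: LiN(i-Pr)2, THF, −78 °C; MeI, −78 °C to rt
Reagents that add atoms: iodomethane, CI
Why: Stork–Danheiser kinetic α′-alkylation of a vinylogous ester: lithium diisopropylamide removes the C6 proton to give cross-conjugated enolate 13, which is C-methylated at that carbon only; the new stereocentre is racemic and is flattened again in step 7.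

Step 7
Reactants: 14 3-(benzyloxy)-6-methylcyclohex-2-en-1-one
Product: 16 1-(benzyloxy)-3-[(tert-butyldimethylsilyl)oxy]-4-methylcyclohexa-1,3-diene, via lithium 5-(benzyloxy)-2-methylcyclohexa-1,5-dien-1-olate 15 (not isolated)
Conditions: LiN(i-Pr)2, THF, −78 °C; TBSCl, DMPU, −78 °C to rt; filtration through basic alumina
Reagents that add atoms: tert-butyldimethylsilyl chloride, CC(C)(C)[Si](C)(C)Cl
Why: A second kinetic deprotonation at the same α′ carbon gives tetrasubstituted enolate 15, and O-silylation of the lithium enolate in the presence of DMPU (silyl enol ether formation) fixes the 2-silyloxy diene with the methyl group on its terminus; the bulky silyl group is chosen for thermal and hydrolytic stability in step 8.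

Step 8
Reactants: 16 1-(benzyloxy)-3-[(tert-butyldimethylsilyl)oxy]-4-methylcyclohexa-1,3-diene; 9 benzyl 16-methylheptadec-2-ynoate
Product: 18 benzyl 2-(benzyloxy)-4-[(tert-butyldimethylsilyl)oxy]-5-methyl-6-(13-methyltetradecyl)benzoate, via bicyclo[2.2.2]octa-2,5-diene cycloadduct 17 (not isolated)
Conditions: neat, 16 (2.5 equiv), BHT (1 mol %), Ar, sealed tube, 175–180 °C
Reagents that add atoms: none
Why: The s-cis-locked, doubly oxygenated diene of 16 and the electron-poor triple bond of 9 should combine in a thermal, concerted but asynchronous [4+2] cycloaddition to bicyclo[2.2.2]octa-2,5-diene 17, which then loses its CH2CH2 bridge as ethene in a retro-[4+2] step to leave the benzene ring (Alder–Rickert reaction). The closest known reaction type is the Alder–Rickert aromatisation of 1-alkoxy-3-silyloxycyclohexa-1,3-dienes with 2-alkynoates to 2-alkoxy-4-silyloxybenzoates; the present diene differs only by a methyl group on its terminus. The one ring is closed intermolecularly in a suprafacial [4π+2π] mode, forming C1–C2 and C5–C6 (benzoate numbering) at the same time. No stereocentre survives: the bridgeheads of 17 are racemic and become aromatic carbons. The selectivity needed is regiochemical, and both oxygen donors secure it by placing the largest HOMO coefficient on the methyl-bearing diene terminus, which bonds to the β-carbon of the ynoate (largest LUMO coefficient), so the benzyloxy group ends ortho to the ester and the methyl group ortho to the chain. Loss of gaseous ethene makes the aromatisation irreversible without an oxidant, and the excess of diene, the radical inhibitor and the robust silyl group are there to offset the slow bond formation between two fully substituted carbons.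

Step 9
Reactants: 18 benzyl 2-(benzyloxy)-4-[(tert-butyldimethylsilyl)oxy]-5-methyl-6-(13-methyltetradecyl)benzoate
Product: 19 benzyl 2-(benzyloxy)-4-hydroxy-5-methyl-6-(13-methyltetradecyl)benzoate
Conditions: TBAF, AcOH, THF, 0 °C
Reagents that add atoms: none
Why: Fluoride-induced cleavage of an aryl silyl ether, driven by the strong Si–F bond; acetic acid buffers the phenoxide so that the hindered benzyl ester and the benzyl ether are left alone.

Step 10
Reactants: 19 benzyl 2-(benzyloxy)-4-hydroxy-5-methyl-6-(13-methyltetradecyl)benzoate
Product: 21 2,4-dihydroxy-5-methyl-6-(13-methyltetradecyl)benzoic acid, via 2-(benzyloxy)-4-hydroxy-5-methyl-6-(13-methyltetradecyl)benzoic acid 20 (not isolated)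
Conditions: H2 (1 atm), 10% Pd/C, EtOAc–MeOH, rt; filter, concentrate below 30 °C
Reagents that add atoms: none
Why: Heterogeneous catalytic hydrogenolysis of benzylic C–O bonds should remove the ester benzyl group first (acid 20) and then the aryl benzyl ether; cleavage occurs away from the hindered carbonyl under neutral conditions at room temperature, so the decarboxylation-prone acid is never heated or exposed to acid or base.

## Compound list

1 | 11-bromoundecan-1-ol | OCCCCCCCCCCCBr | starting material
2 | isobutylmagnesium bromide (2-methylpropylmagnesium bromide) | CC(C)C[Mg]Br | starting material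
3 | bromomagnesium 11-bromoundecan-1-olate | BrCCCCCCCCCCCO[Mg]Br | intermediate (not isolated)
4 | 13-methyltetradecan-1-ol | CC(C)CCCCCCCCCCCCO | intermediate
5 | 1-bromo-13-methyltetradecane | CC(C)CCCCCCCCCCCCBr | intermediate
6 | 15-methylhexadec-1-yne | CC(C)CCCCCCCCCCCCC#C | intermediate
7 | benzyl chloroformate | O=C(Cl)OCc1ccccc1 | starting material
8 | (15-methylhexadec-1-yn-1-yl)lithium | CC(C)CCCCCCCCCCCCC#C[Li] | intermediate (not isolated)
9 | benzyl 16-methylheptadec-2-ynoate | CC(C)CCCCCCCCCCCCC#CC(=O)OCc1ccccc1 | intermediate
10 | cyclohexane-1,3-dione | O=C1CCCC(=O)C1 | starting material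
11 | benzyl alcohol | OCc1ccccc1 | starting material
12 | 3-(benzyloxy)cyclohex-2-en-1-one | O=C1C=C(OCc2ccccc2)CCC1 | intermediate
13 | lithium 5-(benzyloxy)cyclohexa-1,5-dien-1-olate | [Li]OC1=CCCC(OCc2ccccc2)=C1 | intermediate (not isolated)
14 | 3-(benzyloxy)-6-methylcyclohex-2-en-1-one (racemic) | CC1CCC(OCc2ccccc2)=CC1=O | intermediate
15 | lithium 5-(benzyloxy)-2-methylcyclohexa-1,5-dien-1-olate | [Li]OC1=C(C)CCC(OCc2ccccc2)=C1 | intermediate (not isolated)
16 | 1-(benzyloxy)-3-[(tert-butyldimethylsilyl)oxy]-4-methylcyclohexa-1,3-diene | CC1=C(O[Si](C)(C)C(C)(C)C)C=C(OCc2ccccc2)CC1 | intermediate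
17 | benzyl 1-(benzyloxy)-5-[(tert-butyldimethylsilyl)oxy]-4-methyl-3-(13-methyltetradecyl)bicyclo[2.2.2]octa-2,5-diene-2-carboxylate (racemic) | CC(C)CCCCCCCCCCCCC1=C(C(=O)OCc2ccccc2)C2(OCc3ccccc3)CCC1(C)C(O[Si](C)(C)C(C)(C)C)=C2 | intermediate (not isolated)
18 | benzyl 2-(benzyloxy)-4-[(tert-butyldimethylsilyl)oxy]-5-methyl-6-(13-methyltetradecyl)benzoate | CC(C)CCCCCCCCCCCCc1c(C)c(O[Si](C)(C)C(C)(C)C)cc(OCc2ccccc2)c1C(=O)OCc1ccccc1 | intermediate
19 | benzyl 2-(benzyloxy)-4-hydroxy-5-methyl-6-(13-methyltetradecyl)benzoate | CC(C)CCCCCCCCCCCCc1c(C)c(O)cc(OCc2ccccc2)c1C(=O)OCc1ccccc1 | intermediate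
20 | 2-(benzyloxy)-4-hydroxy-5-methyl-6-(13-methyltetradecyl)benzoic acid | CC(C)CCCCCCCCCCCCc1c(C)c(O)cc(OCc2ccccc2)c1C(=O)O | intermediate (not isolated)
21 | 2,4-dihydroxy-5-methyl-6-(13-methyltetradecyl)benzoic acid | Cc1c(O)cc(O)c(C(=O)O)c1CCCCCCCCCCCCC(C)C | target

## Step count and risks

Total step count: 10. Longest linear sequence: 7 (steps 1–4, then 8–10); the diene arm (steps 5–7) joins at step 8.

**Step 8 (key step).** The most likely failure is that bond formation between the methyl-bearing diene terminus and the chain-bearing alkyne carbon is too slow at temperatures the diene tolerates. Thermal decay of 16 (1,5-hydrogen shift to isomeric dienes, loss of the silyl group, dehydrogenation to a resorcinol diether) and oligomerisation of 9 would then consume the partners before cycloaddition is complete.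

The fallback raises the electrophilicity of the dienophile and separates the bimolecular step from the high-temperature step. It sets out from alkyne 6 and diene 16 and returns at 18.
- Alkynide 8, made from 6 as in step 4, is formylated with DMF (inverse quench into aqueous KH2PO4) to 16-methylheptadec-2-ynal F1.
- F1 and 16 should combine in toluene at about 100 °C, with the same regiochemistry, to 1-(benzyloxy)-5-[(tert-butyldimethylsilyl)oxy]-4-methyl-3-(13-methyltetradecyl)bicyclo[2.2.2]octa-2,5-diene-2-carbaldehyde F2.
- Once the diene is consumed, F2 is heated to about 160 °C to expel its two-carbon bridge and give 2-(benzyloxy)-4-[(tert-butyldimethylsilyl)oxy]-5-methyl-6-(13-methyltetradecyl)benzaldehyde F3.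
- Pinnick oxidation (NaClO2, NaH2PO4, 2-methylbut-2-ene, t-BuOH–water) gives 2-(benzyloxy)-4-[(tert-butyldimethylsilyl)oxy]-5-methyl-6-(13-methyltetradecyl)benzoic acid F4.
- Alkylation of the carboxylate of F4 with benzyl bromide and KHCO3 in DMF returns ester 18.

If the methyl group on the diene is itself the obstacle, the detour under step 7 removes it.

**Step 7.** The C6 methine of 14 is more hindered than the CH2 of 12. Incomplete enolisation, proton transfer to the γ-position and sluggish O-silylation of the tetrasubstituted enolate could give the cross-conjugated diene contaminated with its linear isomer, and hydrolysis on isolation would erode it further.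

The fallback takes the methyl group out of the diene and installs it on the arene. It sets out from enone 12 and ynoate 9 and returns at 18.
- Enolate 13 is O-silylated under the conditions of step 7 to 1-(benzyloxy)-3-[(tert-butyldimethylsilyl)oxy]cyclohexa-1,3-diene F5.
- F5 and 9 undergo the Alder–Rickert reaction in its directly precedented substitution pattern, through benzyl 1-(benzyloxy)-5-[(tert-butyldimethylsilyl)oxy]-3-(13-methyltetradecyl)bicyclo[2.2.2]octa-2,5-diene-2-carboxylate F6, to benzyl 2-(benzyloxy)-4-[(tert-butyldimethylsilyl)oxy]-6-(13-methyltetradecyl)benzoate F7.
- Bromination of F7 with N-bromosuccinimide in acetonitrile should go para to the benzyloxy group, at C5 and not at C3 between the two oxygens, giving benzyl 2-(benzyloxy)-5-bromo-4-[(tert-butyldimethylsilyl)oxy]-6-(13-methyltetradecyl)benzoate F8.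
- Negishi coupling of F8 with MeZnCl (Pd(OAc)2, SPhos, THF, 60 °C) gives 18.

**Step 10.** Hydrogenolysis may stall, because the waxy substrate adsorbs poorly and the aryl benzyl ether next to the freed carboxyl cleaves slowly. Forcing it by warming or acid would promote protodecarboxylation of the β-resorcylic acid. The fallback is a Lewis-acid debenzylation: BCl3 with pentamethylbenzene as cation scavenger in CH2Cl2 at −78 °C should cleave both benzyl groups of 19, and a cold methanolic quench gives 21 directly. It sets out from 19, returns at 21 and has no new intermediate.

**Step 1.** Alkoxide 3 is poorly soluble in cold THF, so coupling may lag behind halogen–magnesium exchange, elimination and homocoupling of the Grignard reagent. The fallback builds the same bond by olefination and sets out from 1, returning at 4.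
- Bromide 1 is heated with PPh3 in acetonitrile to give (11-hydroxyundecyl)triphenylphosphonium bromide F9.
- Two equivalents of NaN(SiMe3)2 in THF convert F9 into sodium 11-(triphenyl-λ5-phosphanylidene)undecan-1-olate F10.
- Wittig reaction of F10 with 2-methylpropanal gives (Z)-13-methyltetradec-11-en-1-ol F11.
- Hydrogenation of F11 (H2, Pd/C, EtOAc) gives 4.

## Further compounds

F1 | step 8 | 16-methylheptadec-2-ynal | CC(C)CCCCCCCCCCCCC#CC=O
F2 | step 8 | 1-(benzyloxy)-5-[(tert-butyldimethylsilyl)oxy]-4-methyl-3-(13-methyltetradecyl)bicyclo[2.2.2]octa-2,5-diene-2-carbaldehyde (racemic) | CC(C)CCCCCCCCCCCCC1=C(C=O)C2(OCc3ccccc3)CCC1(C)C(O[Si](C)(C)C(C)(C)C)=C2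
F3 | step 8 | 2-(benzyloxy)-4-[(tert-butyldimethylsilyl)oxy]-5-methyl-6-(13-methyltetradecyl)benzaldehyde | CC(C)CCCCCCCCCCCCc1c(C)c(O[Si](C)(C)C(C)(C)C)cc(OCc2ccccc2)c1C=O
F4 | step 8 | 2-(benzyloxy)-4-[(tert-butyldimethylsilyl)oxy]-5-methyl-6-(13-methyltetradecyl)benzoic acid | CC(C)CCCCCCCCCCCCc1c(C)c(O[Si](C)(C)C(C)(C)C)cc(OCc2ccccc2)c1C(=O)O
F5 | step 7 | 1-(benzyloxy)-3-[(tert-butyldimethylsilyl)oxy]cyclohexa-1,3-diene | CC(C)(C)[Si](C)(C)OC1=CCCC(OCc2ccccc2)=C1
F6 | step 7 | benzyl 1-(benzyloxy)-5-[(tert-butyldimethylsilyl)oxy]-3-(13-methyltetradecyl)bicyclo[2.2.2]octa-2,5-diene-2-carboxylate (racemic) | CC(C)CCCCCCCCCCCCC1=C(C(=O)OCc2ccccc2)C2(OCc3ccccc3)CCC1C(O[Si](C)(C)C(C)(C)C)=C2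
F7 | step 7 | benzyl 2-(benzyloxy)-4-[(tert-butyldimethylsilyl)oxy]-6-(13-methyltetradecyl)benzoate | CC(C)CCCCCCCCCCCCc1cc(O[Si](C)(C)C(C)(C)C)cc(OCc2ccccc2)c1C(=O)OCc1ccccc1
F8 | step 7 | benzyl 2-(benzyloxy)-5-bromo-4-[(tert-butyldimethylsilyl)oxy]-6-(13-methyltetradecyl)benzoate | CC(C)CCCCCCCCCCCCc1c(Br)c(O[Si](C)(C)C(C)(C)C)cc(OCc2ccccc2)c1C(=O)OCc1ccccc1
F0 | step 10 | none | none
F9 | step 1 | (11-hydroxyundecyl)triphenylphosphonium bromide | OCCCCCCCCCCC[P+](c1ccccc1)(c1ccccc1)c1ccccc1.[Br-]
F10 | step 1 | sodium 11-(triphenyl-λ5-phosphanylidene)undecan-1-olate | [Na]OCCCCCCCCCCC=P(c1ccccc1)(c1ccccc1)c1ccccc1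
F11 | step 1 | (Z)-13-methyltetradec-11-en-1-ol | CC(C)/C=C\CCCCCCCCCCO
A1 | alternative 1 | methyl 5-methyl-6-(13-methyltetradecyl)-2,4-dioxocyclohexane-1-carboxylate (mixture of diastereomers) | COC(=O)C1C(=O)CC(=O)C(C)C1CCCCCCCCCCCCC(C)C
A2 | alternative 1 | methyl 2-acetyl-16-methylheptadec-2-enoate | CC(C)CCCCCCCCCCCCC=C(C(C)=O)C(=O)OC
A3 | alternative 1 | 1-methoxy-1-(trimethylsilyloxy)prop-1-ene | CC=C(OC)O[Si](C)(C)C
A4 | alternative 2 | 3-ethoxy-4-methyl-5-(13-methyltetradecyl)phenol | CCOc1cc(O)cc(CCCCCCCCCCCCC(C)C)c1C
A5 | alternative 2 | 2-methyl-3-(13-methyltetradecyl)cyclobut-2-en-1-one | CC1=C(CCCCCCCCCCCCC(C)C)CC1=O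
A6 | alternative 2 | ethoxyethyne | CCOC#C
A7 | alternative 3 | benzyl 2,4-dihydroxy-5-methyl-6-(13-methyltetradecyl)benzoate | Cc1c(O)cc(O)c(C(=O)OCc2ccccc2)c1CCCCCCCCCCCCC(C)C
A8 | alternative 3 | 6-(3,17-dimethyl-2,4-dioxooctadecyl)-2,2-dimethyl-4H-1,3-dioxin-4-one | CC(C)CCCCCCCCCCCCC(=O)C(C)C(=O)CC1=CC(=O)OC(C)(C)O1
A9 | alternative 3 | benzyl 6,20-dimethyl-3,5,7-trioxohenicosanoate | CC(C)CCCCCCCCCCCCC(=O)C(C)C(=O)CC(=O)CC(=O)OCc1ccccc1
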